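**Retrosynthetic overview**
- Kanzonol C (18) comes from its 4,4'-bis(methoxymethyl) ether 17 by acetal cleavage.
- The strategy rests on ring A, a 1,2,3,4-tetrasubstituted benzene (acyl at C1', OH at C2', prenyl at C3', O at C4'). This pattern is that of a cyclohexane-1,3-dione alkylated at C2 and acylated at C4, which as the enol ether is C6 of the cyclohexenone.
- Ring A of 17 is therefore made last, by dehydrogenation across C5–C6 of the 6-cinnamoylcyclohexenone 12. Ring B is aromatic from the start.
- 12 comes from C6 acylation of the kinetic enolate of the MOM vinylogous ester 4 with the ring B cinnamoyl imidazolide 10.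
- 4 comes from cyclohexane-1,3-dione (C2 prenylation, O-MOM). 10 comes from 4-hydroxybenzaldehyde (ortho prenylation, MOM, Knoevenagel–Doebner, CDI).

Key step: step 8

Remark: 12 is written as the 1,3-diketone, although it should exist mainly as its hydrogen-bonded enol. Its C6 centre is racemic and is removed in step 8. The target has no stereocentre; its one E alkene is set in step 5. "Prenyl" means 3-methylbut-2-en-1-yl.

**Step 1**
Reactants: 1 cyclohexane-1,3-dione; 2 prenyl bromide (1-bromo-3-methylbut-2-ene)
Product: 3 2-(3-methylbut-2-en-1-yl)cyclohexane-1,3-dione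
Conditions: KOH (1.0 equiv), H2O, 2 (1.1 equiv), 0 °C → rt; acidify, extract product into aq. NaHCO3, re-acidify
Reagents that add atoms: none
Why: C-alkylation of the 1,3-dione enolate in water, where the hydrogen-bonded oxygen is shielded and the soft allylic bromide is taken up at C2, the only carbon between the two carbonyls; neutral O-alkyl and dialkyl by-products are removed by the base extraction.

**Step 2**
Reactants: 3 2-(3-methylbut-2-en-1-yl)cyclohexane-1,3-dione
Product: 4 3-(methoxymethoxy)-2-(3-methylbut-2-en-1-yl)cyclohex-2-en-1-one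
Conditions: MOMCl (1.2 equiv), iPr2NEt (1.5 equiv), CH2Cl2, 0 °C → rt; chromatography on Et3N-deactivated silica
Reagents that add atoms: chloromethyl methyl ether (MOMCl), COCCl
Why: O-alkylation of the dione enolate by the hard oxocarbenium-type electrophile gives the vinylogous ester, and because 3 is symmetric only one enol ether can form.

**Step 3**
Reactants: 5 4-hydroxybenzaldehyde; 2 prenyl bromide
Product: 6 4-hydroxy-3-(3-methylbut-2-en-1-yl)benzaldehyde
Conditions: KOH (1.0 equiv, 10% aq.), 2 (1.0 equiv), rt, 24–48 h; acidify, chromatography (unreacted 5 recovered)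
Reagents that add atoms: none
Why: ortho C-alkylation of the phenoxide in water, where solvation of oxygen favours attack through carbon; the para position is blocked by the formyl group, so only the ortho C-alkyl isomer can arise.

**Step 4**
Reactants: 6 4-hydroxy-3-(3-methylbut-2-en-1-yl)benzaldehyde
Product: 7 4-(methoxymethoxy)-3-(3-methylbut-2-en-1-yl)benzaldehyde
Conditions: MOMCl (1.3 equiv), iPr2NEt (2 equiv), CH2Cl2, 0 °C → rt
Reagents that add atoms: chloromethyl methyl ether (MOMCl), COCCl
Why: Williamson-type acetal formation on the acidic para-formyl phenol; the aldehyde and the prenyl group are inert to these conditions.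

**Step 5**
Reactants: 7 4-(methoxymethoxy)-3-(3-methylbut-2-en-1-yl)benzaldehyde; 8 malonic acid
Product: 9 (E)-3-[4-(methoxymethoxy)-3-(3-methylbut-2-en-1-yl)phenyl]prop-2-enoic acid
Conditions: 8 (2 equiv), pyridine, piperidine (0.1 equiv), 90 °C; cold dilute citric acid work-up
Reagents that add atoms: none
Why: Knoevenagel–Doebner condensation with decarboxylation should give the E-cinnamic acid under thermodynamic control, in a basic medium that leaves the MOM acetal intact.

**Step 6**
Reactants: 9 (E)-3-[4-(methoxymethoxy)-3-(3-methylbut-2-en-1-yl)phenyl]prop-2-enoic acid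
Product: 10 (E)-1-(1H-imidazol-1-yl)-3-[4-(methoxymethoxy)-3-(3-methylbut-2-en-1-yl)phenyl]prop-2-en-1-one
Conditions: CDI (1.05 equiv), THF, rt; then CH2Cl2, brief cold-water wash, dry, use at once
Reagents that add atoms: 1,1'-carbonyldiimidazole (CDI), O=C(n1ccnc1)n1ccnc1
Why: carboxyl activation with CDI gives the acyl imidazolide under neutral conditions that spare the MOM ether, and the wash removes imidazole, whose N–H would otherwise quench the enolate in step 7.

**Step 7**
Reactants: 4 3-(methoxymethoxy)-2-(3-methylbut-2-en-1-yl)cyclohex-2-en-1-one; 10 (E)-1-(1H-imidazol-1-yl)-3-[4-(methoxymethoxy)-3-(3-methylbut-2-en-1-yl)phenyl]prop-2-en-1-one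
Product: 12 3-(methoxymethoxy)-6-[(E)-3-[4-(methoxymethoxy)-3-(3-methylbut-2-en-1-yl)phenyl]prop-2-enoyl]-2-(3-methylbut-2-en-1-yl)cyclohex-2-en-1-one (racemic at C6; mainly enol), via lithium C6-enolate 11 (not isolated)
Conditions: LiN(iPr)2 (LDA, 2.1 equiv), THF, −78 °C, 4 (2.1 equiv); then 10 (1.0 equiv), −78 → −30 °C; aq. NH4Cl (excess 4 recovered)
Reagents that add atoms: none
Why: kinetic α'-deprotonation of the vinylogous ester occurs at C6 only, and the hard lithium enolate should add at low temperature to the acyl carbon of the imidazolide in a Claisen-type C-acylation, with the second equivalent of enolate taking up the acidic proton of the β-diketone formed.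

**Step 8**
Reactants: 12 3-(methoxymethoxy)-6-[(E)-3-[4-(methoxymethoxy)-3-(3-methylbut-2-en-1-yl)phenyl]prop-2-enoyl]-2-(3-methylbut-2-en-1-yl)cyclohex-2-en-1-one
Product: 17 (E)-1-[2-hydroxy-4-(methoxymethoxy)-3-(3-methylbut-2-en-1-yl)phenyl]-3-[4-(methoxymethoxy)-3-(3-methylbut-2-en-1-yl)phenyl]prop-2-en-1-one (Kanzonol C 4,4'-bis(methoxymethyl) ether), via sodium enolate 13 (not isolated), via C6 phenylselenide 14 (not isolated), via C6 selenoxide 15 (not isolated), via cross-conjugated acyl dienone 16 (not isolated)
Conditions: NaH (1.1 equiv), THF, 0 °C; PhSeBr (1.0 equiv), −78 → −40 °C; then pyridine (2 equiv), 30% aq. H2O2 (1.2 equiv), 0 °C → rt; aq. Na2S2O3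
Reagents that add atoms: none
Why: NaH converts the β-diketone 12 into its delocalised sodium enolate 13, whose central carbon C6 attacks the selenium of PhSeBr to give the quaternary selenide 14; H2O2 then oxidises selenium to the selenoxide 15, which should undergo syn-elimination below room temperature toward C5, the only carbon bearing a β-hydrogen, and the cross-conjugated acyl dienone 16 tautomerises by a pyridine-assisted proton shift from C4 to oxygen to give the phenol 17. The closest known reaction type is the selenoxide dehydrogenation of β-dicarbonyl compounds, applied here to a substrate that already holds the C2=C3 enol ether double bond, so that a single dehydrogenation reaches the aromatic oxidation level. No ring is closed and no skeletal bond or stereocentre is formed; the racemic C6 centre of 12 is erased and the E alkene is not touched. The step needs chemoselectivity for the enolate over the two trisubstituted prenyl alkenes toward PhSeBr, which the preformed anion, the exact stoichiometry and the low temperature should secure, and for selenium over the alkenes toward the oxidant, which the much higher nucleophilicity of a selenide toward H2O2 should secure. Pyridine buffers the benzeneselenenic acid that is released, so that it should neither add to the prenyl groups nor promote their epoxidation, and the small excess of H2O2 in a non-alkaline medium should leave the new 2'-hydroxychalcone unoxidised. Aromatisation and the hydrogen bond between the C2' hydroxyl and the ketone make the overall change irreversible.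

**Step 9**
Reactants: 17 Kanzonol C 4,4'-bis(methoxymethyl) ether
Product: 18 Kanzonol C, (E)-1-[2,4-dihydroxy-3-(3-methylbut-2-en-1-yl)phenyl]-3-[4-hydroxy-3-(3-methylbut-2-en-1-yl)phenyl]prop-2-en-1-one
Conditions: 3 M aq. HCl, MeOH, rt → 40 °C; NaHCO3 work-up
Reagents that add atoms: none
Why: acid-catalysed acetal solvolysis removes both aryl MOM groups as dimethoxymethane under conditions mild enough that the prenyl groups should not cyclise onto the neighbouring phenols and the chalcone should not close to the flavanone.

**Compound list**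
1 | cyclohexane-1,3-dione | O=C1CCCC(=O)C1 | starting material
2 | prenyl bromide (1-bromo-3-methylbut-2-ene) | CC(C)=CCBr | starting material
3 | 2-(3-methylbut-2-en-1-yl)cyclohexane-1,3-dione | CC(C)=CCC1C(=O)CCCC1=O | intermediate
4 | 3-(methoxymethoxy)-2-(3-methylbut-2-en-1-yl)cyclohex-2-en-1-one | CC(C)=CCC1=C(OCOC)CCCC1=O | intermediate
5 | 4-hydroxybenzaldehyde | O=Cc1ccc(O)cc1 | starting material
6 | 4-hydroxy-3-(3-methylbut-2-en-1-yl)benzaldehyde | CC(C)=CCc1cc(C=O)ccc1O | intermediate
7 | 4-(methoxymethoxy)-3-(3-methylbut-2-en-1-yl)benzaldehyde | CC(C)=CCc1cc(C=O)ccc1OCOC | intermediate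
8 | malonic acid | OC(=O)CC(=O)O | starting material
9 | (E)-3-[4-(methoxymethoxy)-3-(3-methylbut-2-en-1-yl)phenyl]prop-2-enoic acid | CC(C)=CCc1cc(/C=C/C(=O)O)ccc1OCOC | intermediate
10 | (E)-1-(1H-imidazol-1-yl)-3-[4-(methoxymethoxy)-3-(3-methylbut-2-en-1-yl)phenyl]prop-2-en-1-one | CC(C)=CCc1cc(/C=C/C(=O)n2ccnc2)ccc1OCOC | intermediate
11 | lithium 5-(methoxymethoxy)-6-(3-methylbut-2-en-1-yl)cyclohexa-1,5-dien-1-olate (C6-enolate of 4) | [Li+].[O-]C1=CCCC(OCOC)=C1CC=C(C)C | intermediate (not isolated)
12 | 3-(methoxymethoxy)-6-[(E)-3-[4-(methoxymethoxy)-3-(3-methylbut-2-en-1-yl)phenyl]prop-2-enoyl]-2-(3-methylbut-2-en-1-yl)cyclohex-2-en-1-one (racemic at C6) | CC(C)=CCC1=C(OCOC)CCC(C(=O)/C=C/c2ccc(OCOC)c(CC=C(C)C)c2)C1=O | intermediate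
13 | sodium enolate of 12 (delocalised β-diketonate, drawn as the ring enolate) | [Na+].[O-]C1=C(C(=O)/C=C/c2ccc(OCOC)c(CC=C(C)C)c2)CCC(OCOC)=C1CC=C(C)C | intermediate (not isolated)
14 | 12 bearing a phenylselanyl group at C6 (quaternary C6, racemic) | CC(C)=CCC1=C(OCOC)CCC([Se]c2ccccc2)(C(=O)/C=C/c3ccc(OCOC)c(CC=C(C)C)c3)C1=O | intermediate (not isolated)
15 | selenoxide of 14 (mixture of diastereomers at C6 and Se) | CC(C)=CCC1=C(OCOC)CCC([Se](=O)c2ccccc2)(C(=O)/C=C/c3ccc(OCOC)c(CC=C(C)C)c3)C1=O | intermediate (not isolated)
16 | 3-(methoxymethoxy)-6-[(E)-3-[4-(methoxymethoxy)-3-(3-methylbut-2-en-1-yl)phenyl]prop-2-enoyl]-2-(3-methylbut-2-en-1-yl)cyclohexa-2,5-dien-1-one | CC(C)=CCC1=C(OCOC)CC=C(C(=O)/C=C/c2ccc(OCOC)c(CC=C(C)C)c2)C1=O | intermediate (not isolated)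
17 | Kanzonol C 4,4'-bis(methoxymethyl) ether | CC(C)=CCc1c(OCOC)ccc(C(=O)/C=C/c2ccc(OCOC)c(CC=C(C)C)c2)c1O | intermediate
18 | Kanzonol C | CC(C)=CCc1cc(/C=C/C(=O)c2ccc(O)c(CC=C(C)C)c2O)ccc1O | target

**Step count**
Total: 9 steps. Longest linear sequence: 7 steps (steps 3, 4, 5, 6, 7, 8, 9).

**Steps most likely to fail**

1. Step 8. The selenium electrophile, or the benzeneselenenic acid set free on elimination, may add across the prenyl double bonds; the peroxide may epoxidise the prenyl groups or oxidatively cyclise the new 2'-hydroxychalcone. The fallback takes ring A from an arene instead of making it. It sets out from aldehyde 7 and rejoins the route at 17. Commercial 1-(2,4-dihydroxyphenyl)ethanone F1 would be iodinated with I2/HIO3 in aqueous ethanol at the carbon between the two hydroxyls to give 1-(2,4-dihydroxy-3-iodophenyl)ethanone F2. The non-chelated 4-hydroxyl would be protected (MOMCl, iPr2NEt, CH2Cl2) to give 1-[2-hydroxy-3-iodo-4-(methoxymethoxy)phenyl]ethanone F3. Stille coupling with tributyl(3-methylbut-2-en-1-yl)stannane (Pd(PPh3)4 as the zerovalent palladium catalyst, CsF, DMF, 80 °C) would give 1-[2-hydroxy-4-(methoxymethoxy)-3-(3-methylbut-2-en-1-yl)phenyl]ethanone F4. Claisen–Schmidt condensation of F4 with 7 (KOH, EtOH/H2O, rt) would give 17.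

2. Step 7. The enolate may add in conjugate fashion to the β-carbon of the cinnamoyl unit, acylate on oxygen, or be consumed by proton transfer to the more acidic diketone product. The fallback replaces acylation by aldol addition and oxidation. It sets out from 7 and 4 and rejoins at 12. Wittig homologation of 7 with (triphenylphosphoranylidene)acetaldehyde (toluene, 80 °C) would give (E)-3-[4-(methoxymethoxy)-3-(3-methylbut-2-en-1-yl)phenyl]prop-2-enal F5. Addition of enolate 11 (from 4, LDA, THF, −78 °C) to F5 would give 6-[(E)-1-hydroxy-3-[4-(methoxymethoxy)-3-(3-methylbut-2-en-1-yl)phenyl]prop-2-en-1-yl]-3-(methoxymethoxy)-2-(3-methylbut-2-en-1-yl)cyclohex-2-en-1-one F6 as a diastereomer mixture; both centres are erased later. Dess–Martin periodinane (NaHCO3, CH2Cl2, 0 °C) would oxidise F6 to 12.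

3. Step 3. O-alkylation and double alkylation of the phenoxide may outrun the ortho C-alkylation, leaving little of the mono-C-prenyl phenol. The fallback installs the prenyl group by cross-coupling. It replaces starting material 5 and rejoins at 7. Commercial 3-bromo-4-hydroxybenzaldehyde F7 would be protected (MOMCl, iPr2NEt, CH2Cl2) to give 3-bromo-4-(methoxymethoxy)benzaldehyde F8. Stille coupling of F8 with tributyl(3-methylbut-2-en-1-yl)stannane (Pd(PPh3)4 as the zerovalent palladium catalyst, DMF, 90 °C) would give 7 directly.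

**Further compounds**
F1 | step 8 | 1-(2,4-dihydroxyphenyl)ethanone | CC(=O)c1ccc(O)cc1O
F2 | step 8 | 1-(2,4-dihydroxy-3-iodophenyl)ethanone | CC(=O)c1ccc(O)c(I)c1O
F3 | step 8 | 1-[2-hydroxy-3-iodo-4-(methoxymethoxy)phenyl]ethanone | CC(=O)c1ccc(OCOC)c(I)c1O
F4 | step 8 | 1-[2-hydroxy-4-(methoxymethoxy)-3-(3-methylbut-2-en-1-yl)phenyl]ethanone | CC(=O)c1ccc(OCOC)c(CC=C(C)C)c1O
F5 | step 7 | (E)-3-[4-(methoxymethoxy)-3-(3-methylbut-2-en-1-yl)phenyl]prop-2-enal | CC(C)=CCc1cc(/C=C/C=O)ccc1OCOC
F6 | step 7 | 6-[(E)-1-hydroxy-3-[4-(methoxymethoxy)-3-(3-methylbut-2-en-1-yl)phenyl]prop-2-en-1-yl]-3-(methoxymethoxy)-2-(3-methylbut-2-en-1-yl)cyclohex-2-en-1-one (diastereomer mixture, racemic) | CC(C)=CCC1=C(OCOC)CCC(C(O)/C=C/c2ccc(OCOC)c(CC=C(C)C)c2)C1=O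
F7 | step 3 | 3-bromo-4-hydroxybenzaldehyde | O=Cc1ccc(O)c(Br)c1
F8 | step 3 | 3-bromo-4-(methoxymethoxy)benzaldehyde | COCOc1ccc(C=O)cc1Br
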